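**Plan**

- Numbering: the upper isoflavan has O-1, C-2, C-3, C-4, C-4a, O-7 (rings A, C, B); the lower isoflavan (rings A′, C′, B′) is attached through ring B′ to C-4. Cuts, in retrosynthetic order: C-3–C-4 of the upper ring C (key ring closure), O-1–C-2 as an aryl ester C–O bond, C-4–ring B′ (aryllithium plus aldehyde), then O-1′–C-2′ and C-3′=C-4′ of the lower ring C′.
- Forward: the lower isoflavan 11 is built first (arylacetonitrile plus salicylaldehyde gives a 3-arylcoumarin, then the isoflav-3-ene, then asymmetric hydrogenation). Ring B′ as its aryllithium, the ring A aldehyde and the ring B arylacetyl chloride are then joined in one flask.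
- Enabling feature: O-7 of upper ring A is para to C-4a, so C-4 can be unmasked as the exocyclic carbon of a p-quinone methide while O-1, ortho to C-4a, already holds C-2/C-3 as an arylacetate tether.
- Ring C closes by attack of the C-3 ester enolate on C-4. The helpers are removed afterwards: the C-2 carbonyl by LiAlH4 and Mitsunobu closure, the benzyl ethers by hydrogenolysis. The tert-butyl carbonate on C-4 and the silyl group on O-7 are consumed in the key step itself.
- Stereochemistry: C-3′ (R) from iridium-catalysed hydrogenation; C-4 (S) from a chiral ammonium ion pair in the key step; C-3 (R) by equilibration to the trans lactone.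

Key step: step 15

Assumption: the face selectivity of the catalyst-controlled step 7 is taken to be the one drawn; if a model run shows the opposite sense, the enantiomeric ligand is used instead. Step 15 is written for the cinchona salt that gives the drawn sense in a model run.

**Route**

Step 1
Reactants: 1 2-bromo-3-methoxybenzaldehyde
Product: 2 (2-bromo-3-methoxyphenyl)acetonitrile
Conditions: TosMIC, KOtBu, DME, −30 °C → rt; then MeOH, reflux
Reagents that add atoms: tosylmethyl isocyanide (TosMIC), Cc1ccc(cc1)S(=O)(=O)C[N+]#[C-]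
Why: Van Leusen reductive cyanation: the TosMIC anion adds to the aldehyde, the oxazoline opens with loss of sulfinate, and methanolysis leaves the one-carbon-homologated nitrile with the aryl bromide untouched.

Step 2
Reactants: 2 (2-bromo-3-methoxyphenyl)acetonitrile
Product: 4 (2-bromo-5-hydroxy-3-methoxyphenyl)acetonitrile, via arylboronate 3 (not isolated)
Conditions: [Ir(OMe)(cod)]2 (1.5 mol %), 4,4′-di-tert-butyl-2,2′-bipyridine (3 mol %), B2pin2 (0.55 equiv), THF, 80 °C; then KHSO5 (as 2KHSO5·KHSO4·K2SO4), acetone/H2O, rt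
Reagents that add atoms: bis(pinacolato)diboron, CC1(C)OB(OC1(C)C)B1OC(C)(C)C(C)(C)O1 (boryl group of 3 only); potassium peroxymonosulfate, [K+].[O-]S(=O)(=O)OO (phenol oxygen of 4)
Why: Sterically governed iridium-catalysed C–H borylation goes to C-5, the only ring C–H with no ortho substituent, and ipso-oxidation of the boronate gives the phenol para to bromine, which fixes the methoxy/hydroxy pattern of ring B′ without an electrophilic substitution.

Step 3
Reactants: 4 (2-bromo-5-hydroxy-3-methoxyphenyl)acetonitrile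
Product: 5 [5-(benzyloxy)-2-bromo-3-methoxyphenyl]acetonitrile
Conditions: BnBr, K2CO3, acetone, reflux
Reagents that add atoms: benzyl bromide, BrCc1ccccc1
Why: Williamson etherification of the phenoxide; K2CO3 is too weak to alkylate the arylacetonitrile carbon.

Step 4
Reactants: 5 [5-(benzyloxy)-2-bromo-3-methoxyphenyl]acetonitrile; 6 4-(benzyloxy)-2-hydroxybenzaldehyde
Product: 8 7-(benzyloxy)-3-[5-(benzyloxy)-2-bromo-3-methoxyphenyl]-2H-chromen-2-one, via iminochromene 7 (not isolated)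
Conditions: KOtBu (2.2 equiv), DMF, 90 °C; then 1 M HCl, 60 °C
Reagents that add atoms: water, O
Why: Knoevenagel condensation of the arylacetonitrile carbanion with the salicylaldehyde gives the (Z)-acrylonitrile, whose phenoxide closes onto the nitrile to the 2-iminochromene, and mild acid hydrolysis gives the 3-arylcoumarin; the bromine has no ortho hydrogen, so no aryne can form.

Step 5
Reactants: 8 7-(benzyloxy)-3-[5-(benzyloxy)-2-bromo-3-methoxyphenyl]-2H-chromen-2-one
Product: 9 (2Z)-3-[4-(benzyloxy)-2-hydroxyphenyl]-2-[5-(benzyloxy)-2-bromo-3-methoxyphenyl]prop-2-en-1-ol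
Conditions: i-Bu2AlH (4 equiv), CH2Cl2, −78 → 0 °C; aqueous potassium sodium tartrate
Reagents that add atoms: none
Why: 1,2-Reduction of the unsaturated lactone by i-Bu2AlH through the lactol and the ring-opened enal to the allylic alcohol, the Z geometry being fixed by the coumarin ring.

Step 6
Reactants: 9 (2Z)-3-[4-(benzyloxy)-2-hydroxyphenyl]-2-[5-(benzyloxy)-2-bromo-3-methoxyphenyl]prop-2-en-1-ol
Product: 10 7-(benzyloxy)-3-[5-(benzyloxy)-2-bromo-3-methoxyphenyl]-2H-chromene
Conditions: PPh3, DIAD, THF, 0 °C → rt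
Reagents that add atoms: none
Why: Intramolecular Mitsunobu etherification (6-exo-tet) of the phenol onto the activated primary allylic alcohol gives the isoflav-3-ene.

Step 7
Reactants: 10 7-(benzyloxy)-3-[5-(benzyloxy)-2-bromo-3-methoxyphenyl]-2H-chromene
Product: 11 (3R)-7-(benzyloxy)-3-[5-(benzyloxy)-2-bromo-3-methoxyphenyl]chroman
Conditions: H2 (50 bar), [Ir(cod)((S)-tBu-PHOX)][B(3,5-(CF3)2C6H3)4] (2 mol %), CH2Cl2, rt
Reagents that add atoms: none
Why: Iridium N,P-ligand-catalysed asymmetric hydrogenation of a trisubstituted, aryl-conjugated cyclic alkene; the oxazoline stereocenter of the ligand selects the face of C-3′=C-4′ and so sets C-3′ as R, while the aryl bromide and benzyl ethers are inert to this catalyst.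

Step 8
Reactants: 12 2,4-dihydroxybenzaldehyde
Product: 13 4-[(tert-butyldimethylsilyl)oxy]-2-hydroxybenzaldehyde
Conditions: TBSCl (1.05 equiv), imidazole, CH2Cl2, 0 °C
Reagents that add atoms: tert-butyldimethylsilyl chloride, CC(C)(C)[Si](C)(C)Cl
Why: Selective silylation of the 4-hydroxyl, because the 2-hydroxyl is hydrogen-bonded to the formyl group and less nucleophilic.

Step 9
Reactants: 13 4-[(tert-butyldimethylsilyl)oxy]-2-hydroxybenzaldehyde
Product: 14 tert-butyl 5-[(tert-butyldimethylsilyl)oxy]-2-formylphenyl carbonate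
Conditions: Boc2O, 4-dimethylaminopyridine (5 mol %), i-Pr2NEt, CH2Cl2, rt
Reagents that add atoms: di-tert-butyl dicarbonate, CC(C)(C)OC(=O)OC(=O)OC(C)(C)C
Why: Nucleophile-catalysed O-acylation of the chelated phenol with Boc2O.

Step 10
Reactants: 15 2,3-dihydroxy-4-methoxybenzaldehyde
Product: 16 2,3-bis(benzyloxy)-4-methoxybenzaldehyde
Conditions: BnBr (2.4 equiv), K2CO3, DMF, 60 °C
Reagents that add atoms: benzyl bromide, BrCc1ccccc1
Why: Double Williamson etherification of the catechol.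

Step 11
Reactants: 16 2,3-bis(benzyloxy)-4-methoxybenzaldehyde
Product: 17 [2,3-bis(benzyloxy)-4-methoxyphenyl]acetonitrile
Conditions: TosMIC, KOtBu, DME, −30 °C → rt; then MeOH, reflux
Reagents that add atoms: tosylmethyl isocyanide (TosMIC), Cc1ccc(cc1)S(=O)(=O)C[N+]#[C-]
Why: Van Leusen reductive cyanation, as in step 1.

Step 12
Reactants: 17 [2,3-bis(benzyloxy)-4-methoxyphenyl]acetonitrile
Product: 18 [2,3-bis(benzyloxy)-4-methoxyphenyl]acetic acid
Conditions: NaOH, EtOH/H2O, reflux; then HCl to pH 2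
Reagents that add atoms: sodium hydroxide, [Na+].[OH-]; water, O
Why: Base hydrolysis of the nitrile through the primary amide; benzyl and methyl ethers are stable to hydroxide.

Step 13
Reactants: 18 [2,3-bis(benzyloxy)-4-methoxyphenyl]acetic acid
Product: 19 [2,3-bis(benzyloxy)-4-methoxyphenyl]acetyl chloride
Conditions: (COCl)2, DMF (cat.), CH2Cl2, 0 °C → rt; concentrated and used crude
Reagents that add atoms: oxalyl chloride, ClC(=O)C(=O)Cl
Why: Acid chloride formation through the chloroiminium salt of DMF under cold, neutral conditions.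

Step 14
Reactants: 11 (3R)-7-(benzyloxy)-3-[5-(benzyloxy)-2-bromo-3-methoxyphenyl]chroman; 14 tert-butyl 5-[(tert-butyldimethylsilyl)oxy]-2-formylphenyl carbonate; 19 [2,3-bis(benzyloxy)-4-methoxyphenyl]acetyl chloride
Product: 22 5-[(tert-butyldimethylsilyl)oxy]-2-[{4-(benzyloxy)-2-[(3R)-7-(benzyloxy)chroman-3-yl]-6-methoxyphenyl}(tert-butoxycarbonyloxy)methyl]phenyl [2,3-bis(benzyloxy)-4-methoxyphenyl]acetate (both epimers at the carbonate-bearing carbon), via aryllithium 20 (not isolated), via lithium phenoxide 21 (not isolated)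
Conditions: t-BuLi (2.05 equiv), THF, −78 °C; then 14, −78 °C; then 19, −78 → −40 °C; aqueous NH4Cl
Reagents that add atoms: tert-butyllithium, [Li]C(C)(C)C (the lithium of 20 and 21 only; no atom of it remains in 22)
Why: Halogen–lithium exchange gives 20, which adds to the aldehyde; the alkoxide takes over the tert-butoxycarbonyl group from the neighbouring phenol oxygen through a six-membered transition state (anionic O-to-O carbonate shift), and the lithium phenoxide 21 so freed is acylated at −78 °C by 19, the new carbinol center being formed without control because step 15 erases it.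

Step 15
Reactants: 22 5-[(tert-butyldimethylsilyl)oxy]-2-[{4-(benzyloxy)-2-[(3R)-7-(benzyloxy)chroman-3-yl]-6-methoxyphenyl}(tert-butoxycarbonyloxy)methyl]phenyl [2,3-bis(benzyloxy)-4-methoxyphenyl]acetate
Product: 24 (3R,4S)-4-{4-(benzyloxy)-2-[(3R)-7-(benzyloxy)chroman-3-yl]-6-methoxyphenyl}-3-[2,3-bis(benzyloxy)-4-methoxyphenyl]-7-hydroxychroman-2-one, via quinone methide 23 (not isolated)
Conditions: CsF (3 equiv), N-(9-anthracenylmethyl)cinchonidinium or N-(9-anthracenylmethyl)cinchoninium chloride (10 mol %, pseudoenantiomer chosen for the (4S)-lactone), toluene/CH2Cl2 (4:1), −40 → 0 °C; AcOH quench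
Reagents that add atoms: none
Why: Proposed new method: fluoride frees O-7, the phenoxide expels tert-butyl carbonate from C-4 (1,6-elimination) to give p-quinone methide 23, the tert-butoxide left after loss of CO2 deprotonates the arylacetate at C-3, and the ester enolate adds to C-4, so that the only new bond is C-3–C-4 and ring A rearomatises. The closest known reaction types are the Perkin ring closure of salicylaldehyde arylacetates to coumarins (same tether, same ring), ammonium-salt-catalysed 1,6-additions of carbon acids to p-quinone methides made in situ, and cation-directed enantioselective cyclisations of enolates under phase-transfer conditions; their combination on an aryl ester tether has not been shown. The pyranone ring closes in a 6-(enolendo)-endo-trig mode through a half-chair in which the ester has turned so that C-3 lies over C-4. C-4 should be set by the chiral ammonium cation, which stays paired with the enolate and can hydrogen-bond through its C-9 hydroxyl to the quinone methide carbonyl and so shield one face of C-4; C-3 is epimerisable next to the lactone carbonyl and should settle trans to the 4-aryl group under the basic conditions. The step needs C-3, not an oxygen, to attack C-4, and needs the electrophile to appear only once the tether is in place: the acyl group on O-1 excludes the ortho-quinone methide, so C-4 becomes electrophilic only through O-7, and the six-membered closure is the only ring size open to the enolate carbon.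

Step 16
Reactants: 24 (3R,4S)-4-{4-(benzyloxy)-2-[(3R)-7-(benzyloxy)chroman-3-yl]-6-methoxyphenyl}-3-[2,3-bis(benzyloxy)-4-methoxyphenyl]-7-hydroxychroman-2-one
Product: 25 (2R,3S)-3-{4-(benzyloxy)-2-[(3R)-7-(benzyloxy)chroman-3-yl]-6-methoxyphenyl}-2-[2,3-bis(benzyloxy)-4-methoxyphenyl]-3-(2,4-dihydroxyphenyl)propan-1-ol
Conditions: LiAlH4 (3 equiv), THF, −20 → 0 °C; water, then aqueous potassium sodium tartrate
Reagents that add atoms: none
Why: Hydride reduction of the aryl lactone to the primary alcohol and the O-1 phenol, after which C-3 is no longer epimerisable.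

Step 17
Reactants: 25 (2R,3S)-3-{4-(benzyloxy)-2-[(3R)-7-(benzyloxy)chroman-3-yl]-6-methoxyphenyl}-2-[2,3-bis(benzyloxy)-4-methoxyphenyl]-3-(2,4-dihydroxyphenyl)propan-1-ol
Product: 26 (3R,4S)-4-{4-(benzyloxy)-2-[(3R)-7-(benzyloxy)chroman-3-yl]-6-methoxyphenyl}-3-[2,3-bis(benzyloxy)-4-methoxyphenyl]chroman-7-ol
Conditions: PPh3, DIAD, THF, 0 °C → rt
Reagents that add atoms: none
Why: Intramolecular Mitsunobu etherification (6-exo-tet) of the O-1 phenol onto the primary alcohol re-forms ring C at the ether level, as in chroman syntheses from 2-aryl-3-(2-hydroxyphenyl)propanols; the O-7 phenol cannot reach the carbinol and no stereocenter is involved.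

Step 18
Reactants: 26 (3R,4S)-4-{4-(benzyloxy)-2-[(3R)-7-(benzyloxy)chroman-3-yl]-6-methoxyphenyl}-3-[2,3-bis(benzyloxy)-4-methoxyphenyl]chroman-7-ol
Product: 27 (3R,4S)-3-(2,3-dihydroxy-4-methoxyphenyl)-4-{4-hydroxy-2-[(3R)-7-hydroxychroman-3-yl]-6-methoxyphenyl}chroman-7-ol (target)
Conditions: H2 (1 atm), 10% Pd/C, EtOAc/MeOH (1:1), rt
Reagents that add atoms: none
Why: Hydrogenolysis of the four benzyl ethers; the chroman C–O bonds are not benzylic and the two methyl ethers stay.

**Compound list**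

1 | 2-bromo-3-methoxybenzaldehyde | COc1cccc(C=O)c1Br | starting material
2 | (2-bromo-3-methoxyphenyl)acetonitrile | COc1cccc(CC#N)c1Br | intermediate
3 | [2-bromo-3-methoxy-5-(4,4,5,5-tetramethyl-1,3,2-dioxaborolan-2-yl)phenyl]acetonitrile | COc1cc(B2OC(C)(C)C(C)(C)O2)cc(CC#N)c1Br | intermediate (not isolated)
4 | (2-bromo-5-hydroxy-3-methoxyphenyl)acetonitrile | COc1cc(O)cc(CC#N)c1Br | intermediate
5 | [5-(benzyloxy)-2-bromo-3-methoxyphenyl]acetonitrile | COc1cc(OCc2ccccc2)cc(CC#N)c1Br | intermediate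
6 | 4-(benzyloxy)-2-hydroxybenzaldehyde | O=Cc1ccc(OCc2ccccc2)cc1O | starting material
7 | 7-(benzyloxy)-3-[5-(benzyloxy)-2-bromo-3-methoxyphenyl]-2H-chromen-2-imine | COc1cc(OCc2ccccc2)cc(C2=Cc3ccc(OCc4ccccc4)cc3OC2=N)c1Br | intermediate (not isolated)
8 | 7-(benzyloxy)-3-[5-(benzyloxy)-2-bromo-3-methoxyphenyl]-2H-chromen-2-one | COc1cc(OCc2ccccc2)cc(C2=Cc3ccc(OCc4ccccc4)cc3OC2=O)c1Br | intermediate
9 | (2Z)-3-[4-(benzyloxy)-2-hydroxyphenyl]-2-[5-(benzyloxy)-2-bromo-3-methoxyphenyl]prop-2-en-1-ol | OC/C(=C\c1ccc(OCc2ccccc2)cc1O)c1cc(OCc2ccccc2)cc(OC)c1Br | intermediate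
10 | 7-(benzyloxy)-3-[5-(benzyloxy)-2-bromo-3-methoxyphenyl]-2H-chromene | COc1cc(OCc2ccccc2)cc(C2=Cc3ccc(OCc4ccccc4)cc3OC2)c1Br | intermediate
11 | (3R)-7-(benzyloxy)-3-[5-(benzyloxy)-2-bromo-3-methoxyphenyl]chroman | COc1cc(OCc2ccccc2)cc([C@@H]2COc3cc(OCc4ccccc4)ccc3C2)c1Br | intermediate
12 | 2,4-dihydroxybenzaldehyde | O=Cc1ccc(O)cc1O | starting material
13 | 4-[(tert-butyldimethylsilyl)oxy]-2-hydroxybenzaldehyde | CC(C)(C)[Si](C)(C)Oc1ccc(C=O)c(O)c1 | intermediate
14 | tert-butyl 5-[(tert-butyldimethylsilyl)oxy]-2-formylphenyl carbonate | CC(C)(C)OC(=O)Oc1cc(O[Si](C)(C)C(C)(C)C)ccc1C=O | intermediate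
15 | 2,3-dihydroxy-4-methoxybenzaldehyde | COc1ccc(C=O)c(O)c1O | starting material
16 | 2,3-bis(benzyloxy)-4-methoxybenzaldehyde | COc1ccc(C=O)c(OCc2ccccc2)c1OCc1ccccc1 | intermediate
17 | [2,3-bis(benzyloxy)-4-methoxyphenyl]acetonitrile | COc1ccc(CC#N)c(OCc2ccccc2)c1OCc1ccccc1 | intermediate
18 | [2,3-bis(benzyloxy)-4-methoxyphenyl]acetic acid | COc1ccc(CC(=O)O)c(OCc2ccccc2)c1OCc1ccccc1 | intermediate
19 | [2,3-bis(benzyloxy)-4-methoxyphenyl]acetyl chloride | COc1ccc(CC(=O)Cl)c(OCc2ccccc2)c1OCc1ccccc1 | intermediate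
20 | {4-(benzyloxy)-2-[(3R)-7-(benzyloxy)chroman-3-yl]-6-methoxyphenyl}lithium | COc1cc(OCc2ccccc2)cc([C@@H]2COc3cc(OCc4ccccc4)ccc3C2)c1[Li] | intermediate (not isolated)
21 | lithium 2-[{4-(benzyloxy)-2-[(3R)-7-(benzyloxy)chroman-3-yl]-6-methoxyphenyl}(tert-butoxycarbonyloxy)methyl]-5-[(tert-butyldimethylsilyl)oxy]phenoxide | [Li+].[O-]c1cc(O[Si](C)(C)C(C)(C)C)ccc1C(OC(=O)OC(C)(C)C)c1c(OC)cc(OCc2ccccc2)cc1[C@@H]1COc2cc(OCc3ccccc3)ccc2C1 | intermediate (not isolated)
22 | 5-[(tert-butyldimethylsilyl)oxy]-2-[{4-(benzyloxy)-2-[(3R)-7-(benzyloxy)chroman-3-yl]-6-methoxyphenyl}(tert-butoxycarbonyloxy)methyl]phenyl [2,3-bis(benzyloxy)-4-methoxyphenyl]acetate (both epimers at the carbonate-bearing carbon) | COc1ccc(CC(=O)Oc2cc(O[Si](C)(C)C(C)(C)C)ccc2C(OC(=O)OC(C)(C)C)c2c(OC)cc(OCc3ccccc3)cc2[C@@H]2COc3cc(OCc4ccccc4)ccc3C2)c(OCc2ccccc2)c1OCc1ccccc1 | intermediate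
23 | 6-[{4-(benzyloxy)-2-[(3R)-7-(benzyloxy)chroman-3-yl]-6-methoxyphenyl}methylidene]-3-oxocyclohexa-1,4-dien-1-yl [2,3-bis(benzyloxy)-4-methoxyphenyl]acetate | COc1ccc(CC(=O)OC2=CC(=O)C=CC2=Cc2c(OC)cc(OCc3ccccc3)cc2[C@@H]2COc3cc(OCc4ccccc4)ccc3C2)c(OCc2ccccc2)c1OCc1ccccc1 | intermediate (not isolated)
24 | (3R,4S)-4-{4-(benzyloxy)-2-[(3R)-7-(benzyloxy)chroman-3-yl]-6-methoxyphenyl}-3-[2,3-bis(benzyloxy)-4-methoxyphenyl]-7-hydroxychroman-2-one | COc1ccc([C@@H]2C(=O)Oc3cc(O)ccc3[C@H]2c2c(OC)cc(OCc3ccccc3)cc2[C@@H]2COc3cc(OCc4ccccc4)ccc3C2)c(OCc2ccccc2)c1OCc1ccccc1 | intermediate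
25 | (2R,3S)-3-{4-(benzyloxy)-2-[(3R)-7-(benzyloxy)chroman-3-yl]-6-methoxyphenyl}-2-[2,3-bis(benzyloxy)-4-methoxyphenyl]-3-(2,4-dihydroxyphenyl)propan-1-ol | COc1ccc([C@H](CO)[C@@H](c2ccc(O)cc2O)c2c(OC)cc(OCc3ccccc3)cc2[C@@H]2COc3cc(OCc4ccccc4)ccc3C2)c(OCc2ccccc2)c1OCc1ccccc1 | intermediate
26 | (3R,4S)-4-{4-(benzyloxy)-2-[(3R)-7-(benzyloxy)chroman-3-yl]-6-methoxyphenyl}-3-[2,3-bis(benzyloxy)-4-methoxyphenyl]chroman-7-ol | COc1ccc([C@@H]2COc3cc(O)ccc3[C@H]2c2c(OC)cc(OCc3ccccc3)cc2[C@@H]2COc3cc(OCc4ccccc4)ccc3C2)c(OCc2ccccc2)c1OCc1ccccc1 | intermediate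
27 | (3R,4S)-3-(2,3-dihydroxy-4-methoxyphenyl)-4-{4-hydroxy-2-[(3R)-7-hydroxychroman-3-yl]-6-methoxyphenyl}chroman-7-ol | COc1ccc([C@@H]2COc3cc(O)ccc3[C@H]2c2c(OC)cc(O)cc2[C@@H]2COc3cc(O)ccc3C2)c(O)c1O | target

**Count and risks**

Total steps: 18. Longest linear sequence: 12 steps (steps 1–7, then 14–18).

Steps most likely to fail:

1. Step 15 (proposed new method). The ion pair may discriminate the two faces of C-4 poorly. Once ring A has become a quinone methide, the arylacetyl group may also leave O-1 by acyl transfer or ketene formation, or the quinone methide may oligomerise through O-7. The fallback is the known amine-catalysed [4+2] reaction of ortho-quinone methides with aldehydes; it sets out from 11, 14 and 17 and comes back at 26. Nitrile 17 is reduced with i-Bu2AlH (toluene, −78 °C, acidic work-up) to [2,3-bis(benzyloxy)-4-methoxyphenyl]acetaldehyde F1. Bromide 11 is lithiated and added to 14 as in step 14, but the phenoxide is quenched with acetic acid at −78 °C to give 2-[{4-(benzyloxy)-2-[(3R)-7-(benzyloxy)chroman-3-yl]-6-methoxyphenyl}(tert-butoxycarbonyloxy)methyl]-5-[(tert-butyldimethylsilyl)oxy]phenol F2. F2, F1, (R)-2-[diphenyl(trimethylsilyloxy)methyl]pyrrolidine (20 mol %) and NaHCO3 in CH2Cl2 should give the trans lactol (3R,4S)-4-{4-(benzyloxy)-2-[(3R)-7-(benzyloxy)chroman-3-yl]-6-methoxyphenyl}-3-[2,3-bis(benzyloxy)-4-methoxyphenyl]-7-[(tert-butyldimethylsilyl)oxy]chroman-2-ol F3. This forms through the ortho-quinone methide (O-1 is now free) and the enamine of F1, with the (R)-catalyst chosen by the usual enamine shielding model. Et3SiH/BF3·OEt2 (CH2Cl2, −78 °C) reduces the lactol carbon to give tert-butyl{[(3R,4S)-4-{4-(benzyloxy)-2-[(3R)-7-(benzyloxy)chroman-3-yl]-6-methoxyphenyl}-3-[2,3-bis(benzyloxy)-4-methoxyphenyl]chroman-7-yl]oxy}dimethylsilane F4, and Bu4NF in THF removes the silyl group to give 26. Steps 16 and 17 are then not needed.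

2. Step 14. Lithium phenoxide 21 may lose tert-butyl carbonate (ortho-quinone methide formation) before it is acylated and then capture a second aryllithium, or the acid chloride may be converted into a ketene. The fallback changes the order of events; it sets out from 11, 13 and 18 and comes back at 22. Lithiated 11 is added at −78 °C to the lithium phenoxide of 13 (made with LiN(SiMe3)2) to give 2-[{4-(benzyloxy)-2-[(3R)-7-(benzyloxy)chroman-3-yl]-6-methoxyphenyl}(hydroxy)methyl]-5-[(tert-butyldimethylsilyl)oxy]phenol F5. The phenol oxygen alone is esterified with acid 18 (EDC·HCl, 4-dimethylaminopyridine cat., CH2Cl2, 0 °C; the hindered benzhydrol does not react) to give 5-[(tert-butyldimethylsilyl)oxy]-2-[{4-(benzyloxy)-2-[(3R)-7-(benzyloxy)chroman-3-yl]-6-methoxyphenyl}(hydroxy)methyl]phenyl [2,3-bis(benzyloxy)-4-methoxyphenyl]acetate F6. Its benzhydrol is then converted into the tert-butyl carbonate (Boc2O, 4-dimethylaminopyridine, CH2Cl2) to give 22.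

3. Step 7. Hydrogen delivery may be slow or poorly face-selective because the 2-bromo-3-methoxyaryl group is twisted out of conjugation with the alkene, and bromine may be lost on long exposure. The fallback sets out from 9 and comes back at 11. The allylic alcohol 9 is hydrogenated under hydroxyl direction with Ru(OAc)2(BINAP), used as whichever enantiomer delivers the (2R)-alcohol, and H2 in MeOH to (2R)-3-[4-(benzyloxy)-2-hydroxyphenyl]-2-[5-(benzyloxy)-2-bromo-3-methoxyphenyl]propan-1-ol F7. Mitsunobu closure (PPh3, DIAD, THF) then gives 11 directly, bypassing chromene 10.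

**Further compounds**

F1 | step 15 | [2,3-bis(benzyloxy)-4-methoxyphenyl]acetaldehyde | COc1ccc(CC=O)c(OCc2ccccc2)c1OCc1ccccc1
F2 | step 15 | 2-[{4-(benzyloxy)-2-[(3R)-7-(benzyloxy)chroman-3-yl]-6-methoxyphenyl}(tert-butoxycarbonyloxy)methyl]-5-[(tert-butyldimethylsilyl)oxy]phenol | CC(C)(C)OC(=O)OC(c1ccc(O[Si](C)(C)C(C)(C)C)cc1O)c1c(OC)cc(OCc2ccccc2)cc1[C@@H]1COc2cc(OCc3ccccc3)ccc2C1
F3 | step 15 | (3R,4S)-4-{4-(benzyloxy)-2-[(3R)-7-(benzyloxy)chroman-3-yl]-6-methoxyphenyl}-3-[2,3-bis(benzyloxy)-4-methoxyphenyl]-7-[(tert-butyldimethylsilyl)oxy]chroman-2-ol | COc1ccc([C@@H]2C(O)Oc3cc(O[Si](C)(C)C(C)(C)C)ccc3[C@H]2c2c(OC)cc(OCc3ccccc3)cc2[C@@H]2COc3cc(OCc4ccccc4)ccc3C2)c(OCc2ccccc2)c1OCc1ccccc1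
F4 | step 15 | tert-butyl{[(3R,4S)-4-{4-(benzyloxy)-2-[(3R)-7-(benzyloxy)chroman-3-yl]-6-methoxyphenyl}-3-[2,3-bis(benzyloxy)-4-methoxyphenyl]chroman-7-yl]oxy}dimethylsilane | COc1ccc([C@@H]2COc3cc(O[Si](C)(C)C(C)(C)C)ccc3[C@H]2c2c(OC)cc(OCc3ccccc3)cc2[C@@H]2COc3cc(OCc4ccccc4)ccc3C2)c(OCc2ccccc2)c1OCc1ccccc1
F5 | step 14 | 2-[{4-(benzyloxy)-2-[(3R)-7-(benzyloxy)chroman-3-yl]-6-methoxyphenyl}(hydroxy)methyl]-5-[(tert-butyldimethylsilyl)oxy]phenol | OC(c1ccc(O[Si](C)(C)C(C)(C)C)cc1O)c1c(OC)cc(OCc2ccccc2)cc1[C@@H]1COc2cc(OCc3ccccc3)ccc2C1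
F6 | step 14 | 5-[(tert-butyldimethylsilyl)oxy]-2-[{4-(benzyloxy)-2-[(3R)-7-(benzyloxy)chroman-3-yl]-6-methoxyphenyl}(hydroxy)methyl]phenyl [2,3-bis(benzyloxy)-4-methoxyphenyl]acetate | COc1ccc(CC(=O)Oc2cc(O[Si](C)(C)C(C)(C)C)ccc2C(O)c2c(OC)cc(OCc3ccccc3)cc2[C@@H]2COc3cc(OCc4ccccc4)ccc3C2)c(OCc2ccccc2)c1OCc1ccccc1
F7 | step 7 | (2R)-3-[4-(benzyloxy)-2-hydroxyphenyl]-2-[5-(benzyloxy)-2-bromo-3-methoxyphenyl]propan-1-ol | COc1cc(OCc2ccccc2)cc([C@H](CO)Cc2ccc(OCc3ccccc3)cc2O)c1Br
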